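The runs come from a simulation with made-up constants; noise was put on by code.

The ratio of starting material to mono adduct was the number I watched, because two steps that both take reagent lose it from their ratio of rates.

in all of them: starting material 0.057 M
- Sunday's: reagent 1.8 equiv; run made earlier
- Thursday's: reagent 1.7 equiv; run made earlier
- blue: reagent 1.50 equiv; time 2.0 h
- teal: reagent 2.20 equiv; time 2.0 h

| run | time / min | mono adduct / % | starting material / % |
|---|---|---|---|
| Sunday's | 15.0 | 21 | 73 |
| Sunday's | 30.0 | 25 | 53 |
| Sunday's | 50.0 | 32 | 39 |
| Sunday's | 60.0 | 31 | 37 |
| Sunday's | 80.0 | 29 | 26 |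
| Thursday's | 6.00 | 10 | 86 |
| Thursday's | 12.0 | 19 | 76 |
| Thursday's | 25.0 | 21 | 64 |
| Thursday's | 40.0 | 33 | 47 |
| Thursday's | 80.0 | 28 | 31 |

(each reading ± 1.5 percentage points)

- which of the two there is more of at the end, blue (bis adduct / mono adduct)
- which of the two there is more of at the end, teal (bis adduct / mono adduct)
- amount of mono adduct at the end, in percent of the starting material charged, blue
- amount of mono adduct at the end, in percent of the starting material charged, teal

- the earlier runs were read with a standard deviation of 1.5 percentage points

At the bench I say mono adduct climbs while more starting material stands than mono adduct, which puts the border at a ratio of one. The readings put it higher. Sunday's top reading came at 50.0 min with the ratio at 1.22, and Thursday's at 40.0 min with 1.42. Their mean, 1.32, carries the scatter of the readings. I called it the crossing ratio, the ratio of starting material to mono adduct at which mono adduct stops gaining. For a plain two-step chain, this is the selectivity factor.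

Sunday's last ratio, 0.897, already lay below the crossing ratio. Charged equivalents times time stood at 1.25 times that reading's value in blue and 1.83 times in teal, so I placed both flasks past the top. Sunday's mono adduct lost 3 points after its top reading. Continuing that slope per equivalent and minute, I reckoned 27.0% for blue and 22.3% for teal. Neither run read bis adduct, and I made no call of mono against bis.

The forecast gave 28% for blue and 19% for teal, with bis adduct ahead in blue and bis adduct ahead in teal: “Bis exceeds mono in both runs.” Blue ended with 28.5% of mono adduct and 19.8% of bis adduct. Teal ended with 25.6% of mono adduct and 33.6% of bis adduct.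

    reagent + other mono adduct → bis adduct (k = 0.00368 M⁻¹ s⁻¹)
    mono adduct ⇌ isomer of the product (K = 0.650, k = 1.80 × 10⁻⁴ s⁻¹)
    reagent + mono adduct → bis adduct (k = 0.00173 M⁻¹ s⁻¹)
    starting material + reagent → other mono adduct (k = 5.70 × 10⁻⁴ M⁻¹ s⁻¹)
    reagent + mono adduct → over-reaction product (k = 6.37 × 10⁻⁴ M⁻¹ s⁻¹)
    starting material + reagent → mono adduct (k = 0.00330 M⁻¹ s⁻¹)

Blue's ratio ended at 0.902, below the crossing ratio, and mono adduct was then made at 0.872 of the rate at which it was used up, each step taken net. The neighbour flask was blue with 0.023 M of starting material. Its ratio ended at 1.92, above the crossing ratio, so the same reckoning placed it on the rising side. It ended with 48.1% of starting material, 25.0% of mono adduct and 7.88% of bis adduct.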